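**Assumption:** the target is read as epicatechin-3-O-gallate-(4β→8)-epicatechin-3-O-gallate-(4β→8)-catechin; (−)-epicatechin, (+)-catechin and 3,4,5-tris(benzyloxy)benzoic acid are bought (enantiopure where chiral), and common reagents (BnBr, DDQ, 2-ethoxyethanol, DCC, H2) are named in the steps and not numbered.

**Retrosynthetic overview**
1. Last operation: global hydrogenolysis of an eighteen-fold O-benzylated trimer.
2. Key disconnection: both C4–C8 interflavan bonds are cut at once, giving two flavan-4-yl cation equivalents (extension units that already carry the 3-O-galloyl ester) and one catechin starter unit. In the forward direction the chain grows in one flask from the terminal unit upward, as proposed for the plant.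
3. The cation precursor comes from tetra-O-benzylepicatechin by DDQ oxidation of C4–H (oxidative entry to the quinone-methide/flavan-4-yl cation), followed by esterification of the 3-OH with tri-O-benzylgallic acid.
4. Rings: none is built, just as the plant's oligomerisation forms no ring. All rings and the C2/C3 centres come from (−)-epicatechin (used twice), (+)-catechin and the gallic acid building block; only the two C4 centres are new (both β, substrate-controlled).

**Route**

Step 1
Reactants: 1 (−)-epicatechin (2R,3R, 2,3-cis)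
Product: 2 5,7,3′,4′-tetra-O-benzyl-(−)-epicatechin (3-OH free)
Conditions: BnBr (4.4 equiv), K2CO3 (5 equiv), DMF, N2, 0 °C to rt
Reagents that add atoms: benzyl bromide, BrCc1ccccc1
Why: Williamson etherification in which K2CO3 deprotonates the four phenols but not the aliphatic 3-OH, so only the phenols are O-benzylated by SN2 and, under oxygen-free conditions at or below room temperature, C2 and C3 are untouched.

Step 2
Reactants: 2 5,7,3′,4′-tetra-O-benzyl-(−)-epicatechin
Product: 3 4β-(2-ethoxyethoxy)-5,7,3′,4′-tetra-O-benzylepicatechin (OCH2CH2OEt at C4 on the β face, trans to the 3α-OH and the 2α-aryl group; 2,3-cis-3,4-trans)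
Conditions: DDQ (2 equiv), HOCH2CH2OEt (10 equiv), CH2Cl2, 0 °C to rt
Reagents that add atoms: 2-ethoxyethanol, CCOCCO
Why: DDQ benzylic C–H oxidation by hydride abstraction at C4 (ortho/para to the two ring A ether oxygens) gives the ring-A-stabilised flavan-4-yl cation, the synthetic counterpart of the biogenetic extension unit, which 2-ethoxyethanol captures from the β face anti to the 2α-aryl and 3α-oxygen substituents, setting the 4β centre (it is ionised again in step 5, so its ratio is not critical).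

Step 3
Reactants: 3 4β-(2-ethoxyethoxy)-5,7,3′,4′-tetra-O-benzylepicatechin; 4 3,4,5-tris(benzyloxy)benzoic acid
Product: 5 4β-(2-ethoxyethoxy)-hepta-O-benzyl-epicatechin 3-O-gallate, i.e. (2R,3R,4S-configured 2,3-cis-3,4-trans) 5,7-bis(benzyloxy)-2-[3,4-bis(benzyloxy)phenyl]-4-(2-ethoxyethoxy)chroman-3-yl 3,4,5-tris(benzyloxy)benzoate
Conditions: DCC (1.5 equiv), DMAP (0.3 equiv), CH2Cl2, 0 °C to rt
Reagents that add atoms: none
Why: Steglich esterification, in which the O-acylisourea of 4 is relayed by DMAP to the hindered secondary 3-OH under neutral conditions that leave the acid-labile C4 acetal intact; the C3–O bond is not broken, so no stereocentre changes.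

Step 4
Reactants: 6 (+)-catechin (2R,3S, 2,3-trans)
Product: 7 5,7,3′,4′-tetra-O-benzyl-(+)-catechin (3-OH free)
Conditions: BnBr (4.4 equiv), K2CO3 (5 equiv), DMF, N2, 0 °C to rt
Reagents that add atoms: benzyl bromide, BrCc1ccccc1
Why: Williamson etherification in which K2CO3 deprotonates the four phenols but not the aliphatic 3-OH, so only the phenols are benzylated and no stereocentre is touched.

Step 5
Reactants: 7 5,7,3′,4′-tetra-O-benzyl-(+)-catechin (1.0 equiv); 5 4β-(2-ethoxyethoxy)-hepta-O-benzyl-epicatechin 3-O-gallate (2.2 equiv in two portions)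
Product: 9 octadeca-O-benzyl-[ECG-(4β→8)-ECG-(4β→8)-catechin] (all eighteen phenols benzylated; terminal 3-OH free), via protected dimer 8 (not isolated)
Conditions: TMSOTf (0.2 equiv), CH2Cl2, 4 Å MS, −78 °C; 5 (1.0 equiv) added over 1 h, then 5 (1.2 equiv) added over 1 h, −78 to −40 °C; Et3N quench
Reagents that add atoms: none
Why: Proposed new method: TMSOTf ionises the C4 acetal of 5 (silicon is chelated by the 2-ethoxyethoxy group) to the ring-A-stabilised flavan-4-yl cation, whose α face is blocked by the 2α-aryl group and the participating 3α-galloyloxy group, so C8 of 7 (the most nucleophilic, least hindered arene position, as in the plant's starter unit) attacks from the β face to give 8 with the first new 4β centre, and the second charge of 5 then extends the chain at C8 of the upper unit of 8 (the site benzylated dimers are known to use), again from the β face, to set the second 4β centre; the closest known reactions are the stepwise TMSOTf-mediated Friedel–Crafts-type couplings of 4-(2-ethoxyethoxy)flavan donors with benzylated monomeric and dimeric flavan-3-ol nucleophiles, here run back to back without isolating the dimer.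

Step 6
Reactants: 9 octadeca-O-benzyl trimer
Product: 10 epicatechin-3-O-gallate-(4β→8)-epicatechin-3-O-gallate-(4β→8)-catechin (target, CNP0269915.2)
Conditions: H2 (1 atm), Pd(OH)2/C, THF–MeOH–H2O (20:20:1), rt; Sephadex LH-20, then lyophilisation
Reagents that add atoms: none
Why: Heterogeneous catalytic hydrogenolysis cleaves the eighteen benzyl aryl ethers, while the two galloyl esters, the C4–C8 bonds, the chroman rings and all eight stereocentres are inert under neutral conditions at room temperature and 1 atm.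

**Compound list**

1 | (−)-epicatechin | O[C@@H]1Cc2c(O)cc(O)cc2O[C@@H]1c1ccc(O)c(O)c1 | starting material
2 | 5,7,3′,4′-tetra-O-benzyl-(−)-epicatechin | O[C@@H]1Cc2c(OCc3ccccc3)cc(OCc3ccccc3)cc2O[C@@H]1c1ccc(OCc3ccccc3)c(OCc3ccccc3)c1 | intermediate
3 | 4β-(2-ethoxyethoxy)-5,7,3′,4′-tetra-O-benzylepicatechin | CCOCCO[C@H]1c2c(OCc3ccccc3)cc(OCc3ccccc3)cc2O[C@H](c2ccc(OCc3ccccc3)c(OCc3ccccc3)c2)[C@@H]1O | intermediate
4 | 3,4,5-tris(benzyloxy)benzoic acid | OC(=O)c1cc(OCc2ccccc2)c(OCc2ccccc2)c(OCc2ccccc2)c1 | starting material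
5 | 4β-(2-ethoxyethoxy)-hepta-O-benzyl-epicatechin 3-O-gallate | CCOCCO[C@H]1c2c(OCc3ccccc3)cc(OCc3ccccc3)cc2O[C@H](c2ccc(OCc3ccccc3)c(OCc3ccccc3)c2)[C@@H]1OC(=O)c1cc(OCc3ccccc3)c(OCc3ccccc3)c(OCc3ccccc3)c1 | intermediate
6 | (+)-catechin | O[C@H]1Cc2c(O)cc(O)cc2O[C@@H]1c1ccc(O)c(O)c1 | starting material
7 | 5,7,3′,4′-tetra-O-benzyl-(+)-catechin | O[C@H]1Cc2c(OCc3ccccc3)cc(OCc3ccccc3)cc2O[C@@H]1c1ccc(OCc3ccccc3)c(OCc3ccccc3)c1 | intermediate
8 | protected dimer, [hepta-O-benzyl-ECG]-(4β→8)-[tetra-O-benzylcatechin] | O=C(O[C@@H]1[C@@H](c2c(OCc5ccccc5)cc(OCc5ccccc5)c3c2O[C@H](c2ccc(OCc5ccccc5)c(OCc5ccccc5)c2)[C@@H](O)C3)c2c(OCc5ccccc5)cc(OCc5ccccc5)cc2O[C@@H]1c1ccc(OCc5ccccc5)c(OCc5ccccc5)c1)c1cc(OCc5ccccc5)c(OCc5ccccc5)c(OCc5ccccc5)c1 | intermediate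
9 | octadeca-O-benzyl-[ECG-(4β→8)-ECG-(4β→8)-catechin] | O=C(O[C@@H]1[C@@H](c2c(OCc5ccccc5)cc(OCc5ccccc5)c3c2O[C@H](c2ccc(OCc5ccccc5)c(OCc5ccccc5)c2)[C@@H](O)C3)c2c(OCc5ccccc5)cc(OCc5ccccc5)c([C@H]3c4c(OCc5ccccc5)cc(OCc5ccccc5)cc4O[C@H](c4ccc(OCc5ccccc5)c(OCc5ccccc5)c4)[C@@H]3OC(=O)c3cc(OCc5ccccc5)c(OCc5ccccc5)c(OCc5ccccc5)c3)c2O[C@@H]1c1ccc(OCc5ccccc5)c(OCc5ccccc5)c1)c1cc(OCc5ccccc5)c(OCc5ccccc5)c(OCc5ccccc5)c1 | intermediate
10 | epicatechin-3-O-gallate-(4β→8)-epicatechin-3-O-gallate-(4β→8)-catechin | O=C(O[C@@H]1[C@@H](c2c(O)cc(O)c3c2O[C@H](c2ccc(O)c(O)c2)[C@@H](O)C3)c2c(O)cc(O)c([C@H]3c4c(O)cc(O)cc4O[C@H](c4ccc(O)c(O)c4)[C@@H]3OC(=O)c3cc(O)c(O)c(O)c3)c2O[C@@H]1c1ccc(O)c(O)c1)c1cc(O)c(O)c(O)c1 | target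

**Totals**
Total steps: 6. Longest linear sequence: 5 (1 → 2 → 3 → 5 → 9 → 10).

**Three steps most likely to fail**

Step 5 (one-pot double coupling). The risk is oligomer statistics: residual dimer 8, tetramer, and self-condensation of donor 5 through its own free C8. A realistic yield of 9 is about 30 %, after size-based separation. The fallback is a capped, stepwise chain extension that sets out from 2 and comes back to the route at 10. Compound 2 is brominated at C8 (NBS, CH2Cl2, −78 °C) to 8-bromo-5,7,3′,4′-tetra-O-benzylepicatechin F1. F1 is oxidised as in step 2 (DDQ, 2-ethoxyethanol, CH2Cl2) to 8-bromo-4β-(2-ethoxyethoxy)-tetra-O-benzylepicatechin F2. F2 is esterified as in step 3 with 4 (DCC, DMAP, CH2Cl2) to the 8-bromo galloylated donor F3. Dimer 8 is made and isolated by adding 5 to a threefold excess of 7 (TMSOTf, CH2Cl2, −78 °C; excess 7 recovered). Compounds 8 and F3 (1:1, TMSOTf, CH2Cl2, −78 °C) give the protected trimer brominated at C8 of the upper unit F4; the bromine blocks both self-condensation of the donor and over-extension. H2, Pd(OH)2/C, Et3N, THF–MeOH–H2O then removes the C–Br bond together with the eighteen benzyl groups and gives 10 directly.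

Step 3 (esterification of a hindered 3-OH next to an acid-labile C4 acetal). The risk is slow acylation with N-acylurea formation, or loss of the 2-ethoxyethoxy group during a long reaction. The fallback puts the ester on before the oxidation; it sets out from 2 and comes back at 5. Esterification of 2 with 4 (DCC, DMAP, CH2Cl2, rt to reflux, on a substrate with no acetal to lose) gives hepta-O-benzyl-epicatechin 3-O-gallate F5. DDQ and 2-ethoxyethanol in CH2Cl2 then oxidise C4 of F5 and give 5, with the 3α-galloyloxy group directing the alcohol to the β face.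

Step 6 (eighteen hydrogenolyses on a crowded substrate). The risk is stalling at partly benzylated, poorly soluble intermediates, and air oxidation of the free polyphenol. The fallback is a non-reductive Lewis-acid debenzylation with a cation scavenger; it sets out from 9, comes back at 10 and makes no new compound. Conditions are BCl3 (excess) and pentamethylbenzene in CH2Cl2 at −78 °C, with a MeOH quench at −78 °C. The benzyl cations are trapped by the non-basic arene, and the aprotic, low-temperature conditions are chosen to spare the esters and the interflavan bonds.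

**Further compounds**

F1 | step 5 | 8-bromo-5,7,3′,4′-tetra-O-benzylepicatechin | O[C@@H]1Cc2c(OCc3ccccc3)cc(OCc3ccccc3)c(Br)c2O[C@@H]1c1ccc(OCc3ccccc3)c(OCc3ccccc3)c1
F2 | step 5 | 8-bromo-4β-(2-ethoxyethoxy)-5,7,3′,4′-tetra-O-benzylepicatechin | CCOCCO[C@H]1c2c(OCc3ccccc3)cc(OCc3ccccc3)c(Br)c2O[C@H](c2ccc(OCc3ccccc3)c(OCc3ccccc3)c2)[C@@H]1O
F3 | step 5 | 8-bromo-4β-(2-ethoxyethoxy)-hepta-O-benzyl-epicatechin 3-O-gallate | CCOCCO[C@H]1c2c(OCc5ccccc5)cc(OCc5ccccc5)c(Br)c2O[C@H](c2ccc(OCc5ccccc5)c(OCc5ccccc5)c2)[C@@H]1OC(=O)c1cc(OCc5ccccc5)c(OCc5ccccc5)c(OCc5ccccc5)c1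
F4 | step 5 | octadeca-O-benzyl trimer brominated at C8 of the upper unit | O=C(O[C@@H]1[C@@H](c2c(OCc5ccccc5)cc(OCc5ccccc5)c3c2O[C@H](c2ccc(OCc5ccccc5)c(OCc5ccccc5)c2)[C@@H](O)C3)c2c(OCc5ccccc5)cc(OCc5ccccc5)c([C@H]3c4c(OCc5ccccc5)cc(OCc5ccccc5)c(Br)c4O[C@H](c4ccc(OCc5ccccc5)c(OCc5ccccc5)c4)[C@@H]3OC(=O)c3cc(OCc5ccccc5)c(OCc5ccccc5)c(OCc5ccccc5)c3)c2O[C@@H]1c1ccc(OCc5ccccc5)c(OCc5ccccc5)c1)c1cc(OCc5ccccc5)c(OCc5ccccc5)c(OCc5ccccc5)c1
F5 | step 3 | hepta-O-benzyl-epicatechin 3-O-gallate | O=C(O[C@@H]1Cc2c(OCc3ccccc3)cc(OCc3ccccc3)cc2O[C@@H]1c1ccc(OCc3ccccc3)c(OCc3ccccc3)c1)c1cc(OCc3ccccc3)c(OCc3ccccc3)c(OCc3ccccc3)c1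
F0 | step 6 | none | none
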